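**Retrosynthetic overview**

1. Locants (target): trione ring C1 (acyl) – C2 (enol OH) – C3 (Me, prenyl) – C4 (C=O) – C5 (spiro) – C6 (C=O); carbocycle C5–C7H2–C8H–C9H–C13(Me)(OH)–C14H2; cyclopentane C8–C9–C10H2–C11H2–C12(Me)(OH).
2. Late disconnections: C5–C7 (intramolecular Mitsunobu C-alkylation, closes the spiro six-membered ring last), C3–prenyl (ligand-controlled dearomative Tsuji–Trost prenylation), C5–C14 (reductive alkylation of acylphloroglucinol 14 with the α-quaternary aldehyde 11).
3. Key disconnection: C9–C10 and C8–C12 in one operation, a radical–polar crossover [3+2] of butenolide 6 (C7 = lactone C=O, C8=C9, ring oxygen on C13) with 1-methylcyclopropanol 7 as its ring-opened 3-oxobutyl radical.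
4. Enabling feature: the cyclopentane edge C12(CH3)(OH)–C11H2–C10H2 is a ring-opened 1-methylcyclopropanol, and the ring-fusion bond C8–C9 lies between C7 (a CH2 that can be carried as a carboxyl carbon) and the carbinol carbon C13, so C7, C8, C9, C13 and the C13 oxygen are a latent butenolide whose alkene accepts C10 at C9 and returns an enolate at C8 for aldol closure onto C12.
5. Ring order: butenolide (metathesis) → cis-fused cyclopentane (key step) → acylated aromatic ring, dearomatised at C3 → spiro cyclohexane; C13 comes from (R)-2-methylglycidol, C8/C9/C12 from the key step, C3 from the ligand, C5 by 1,3-induction from C3.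

Key step: step 5

Remark: 1, 7, 12 and 13 are taken as commercial; enolised β-triketones are drawn in one tautomeric form and all CIP descriptors refer to the forms drawn.

**Route**

Step 1
Reactants: 1 (R)-2-methylglycidol
Product: 2 (S)-tert-butyl[(2-methyloxiran-2-yl)methoxy]diphenylsilane
Conditions: TBDPSCl, imidazole, CH2Cl2, 0 °C → rt
Reagents that add atoms: tert-butyl(chloro)diphenylsilane, CC(C)(C)[Si](Cl)(c1ccccc1)c1ccccc1
Why: Silyl ether formation at the primary hydroxyl leaves the epoxide stereocentre untouched (the descriptor changes only through CIP priorities) and installs the bulky silyloxymethyl group that should shield one butenolide face in the key step.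

Step 2
Reactants: 2
Product: 4 (2S)-1-[(tert-butyldiphenylsilyl)oxy]-2-methylbut-3-en-2-ol, via sulfonium betaine 3 (not isolated)
Conditions: Me3S+ I− (4 equiv), n-BuLi (3.8 equiv), THF, −10 °C → rt
Reagents that add atoms: trimethylsulfonium iodide, C[S+](C)C.[I-]
Why: Dimethylsulfonium methylide should open the epoxide at its CH2 terminus and the betaine should lose dimethyl sulfide by base-induced elimination (sulfonium-ylide one-carbon homologation of an epoxide to an allylic alcohol), so the tertiary carbinol centre keeps its configuration.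

Step 3
Reactants: 4
Product: 5 (2S)-1-[(tert-butyldiphenylsilyl)oxy]-2-methylbut-3-en-2-yl prop-2-enoate
Conditions: acryloyl chloride, i-Pr2NEt, DMAP (cat.), CH2Cl2, 0 °C → rt
Reagents that add atoms: acryloyl chloride, C=CC(=O)Cl
Why: DMAP-catalysed O-acylation of the tertiary allylic alcohol should install the second alkene without touching the stereocentre.

Step 4
Reactants: 5
Product: 6 (5S)-5-{[(tert-butyldiphenylsilyl)oxy]methyl}-5-methylfuran-2(5H)-one
Conditions: second-generation Grubbs catalyst [RuCl2(=CHPh)(PCy3)(H2IMes)] (5 mol %), toluene (0.01 M), 80 °C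
Reagents that add atoms: none
Why: Ring-closing metathesis of the acrylate with the vinyl group should give the five-membered unsaturated lactone, driven by loss of ethene, with the quaternary centre as a spectator.

Step 5
Reactants: 6, 7 1-methylcyclopropan-1-ol
Product: 9 (3S,3aS,6R,6aS)-3-{[(tert-butyldiphenylsilyl)oxy]methyl}-6-hydroxy-3,6-dimethylhexahydro-1H-cyclopenta[c]furan-1-one, via lactone enolate 8 (not isolated)
Conditions: 7 (2 equiv), 2,4,5,6-tetrakis(carbazol-9-yl)isophthalonitrile (4CzIPN, 2 mol %), Cs2CO3 (10 mol %), MeCN (0.1 M), 456 nm LEDs, rt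
Reagents that add atoms: none
Why: Proposed new method: excited 4CzIPN should oxidise the caesium alkoxide of 7, strain-driven β-scission gives the 3-oxobutyl radical, this adds (Giese) to the butenolide β-carbon C9, and the photocatalyst radical anion reduces the resulting α-lactone radical to enolate 8, which adds to its own ketone; the closest known reaction types are the oxidative ring-opening/Giese addition of cyclopropanols and other cycloalkanols to electron-poor alkenes and the conjugate addition–aldol [3+2] annulation of cyclopropanol-derived metal homoenolates. The C9–C10 bond is thus a union of two carbonyl β-carbons (like polarity), made possible by the radical umpolung of the homoenolate, and the C8–C12 bond follows in the polar manifold in the same operation. The cyclopentane closes by a 5-(enolexo)-exo-trig aldol addition. C9 should be set by radical approach anti to the CH2OTBDPS group on the neighbouring quaternary carbon C13, C8 is forced cis by the bicyclo[3.3.0] ring fusion, and C12 should be set by a caesium-bridged aldol transition state that keeps the alkoxide syn to the lactone carbonyl, which is also the expected thermodynamic outcome of a reversible aldol (methyl on the convex face). The step needs the enolate to arise at the lactone α-carbon and not at the more acidic ketone α-positions, which the radical–polar crossover secures because the charge is generated exactly at C8, and it needs discrimination between CH3 and CH2OSi on C13, which the bulky silyl group supplies.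

Step 6
Reactants: 9
Product: 10 (3S,3aS,6R,6aS)-6-hydroxy-3-(hydroxymethyl)-3,6-dimethylhexahydro-1H-cyclopenta[c]furan-1-one
Conditions: HF·pyridine, THF/pyridine, 0 °C → rt
Reagents that add atoms: none
Why: Fluoride cleavage of the silyl ether under non-basic conditions should spare the β-hydroxy lactone from retro-aldol opening and touches no stereocentre.

Step 7
Reactants: 10
Product: 11 (3S,3aS,6R,6aS)-6-hydroxy-3,6-dimethyl-1-oxohexahydro-1H-cyclopenta[c]furan-3-carbaldehyde
Conditions: Dess–Martin periodinane, CH2Cl2, 0 °C → rt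
Reagents that add atoms: none
Why: Dess–Martin oxidation of the primary alcohol should leave the tertiary alcohol alone and give an aldehyde whose quaternary α-carbon can neither enolise nor epimerise.

Step 8
Reactants: 12 2-methylbenzene-1,3,5-triol, 13 (2S)-2-methylbutanoyl chloride
Product: 14 (2S)-2-methyl-1-(2,4,6-trihydroxy-3-methylphenyl)butan-1-one
Conditions: AlCl3 (3 equiv), PhNO2/CH2Cl2, 0 °C → rt; aq. HCl work-up
Reagents that add atoms: none
Why: Friedel–Crafts acylation at one of the two equivalent free ring positions of the electron-rich triol should proceed at low temperature with retention of the α-stereocentre carried in from 13.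

Step 9
Reactants: 11, 14
Product: 16 (2S)-1-(2,4,6-trihydroxy-3-{[(3R,3aS,6R,6aS)-6-hydroxy-3,6-dimethyl-1-oxohexahydro-1H-cyclopenta[c]furan-3-yl]methyl}-5-methylphenyl)-2-methylbutan-1-one, via ortho-quinone methide 15 (not isolated)
Conditions: L-proline (20 mol %), Hantzsch ester (diethyl 2,6-dimethyl-1,4-dihydropyridine-3,5-dicarboxylate, 1.3 equiv), CH2Cl2/EtOH, rt → 40 °C
Reagents that add atoms: none
Why: Three-component reductive alkylation, in which Knoevenagel-type condensation of the aldehyde at the only free ring carbon gives an ortho-quinone methide that takes up hydride from the Hantzsch ester, should form the C5–C14 bond without creating or endangering a stereocentre.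

Step 10
Reactants: 16
Product: 17 (2S)-1-(2,4,6-trihydroxy-3-{(2R)-2-hydroxy-2-[(1S,2R,3R)-3-hydroxy-2-(hydroxymethyl)-3-methylcyclopentyl]propyl}-5-methylphenyl)-2-methylbutan-1-one
Conditions: LiBH4 (6 equiv), THF/MeOH, 0 °C → rt; then aq. HCl (1 M), 0 °C
Reagents that add atoms: none
Why: Borohydride reduction of the lactone should give the primary/tertiary 1,4-diol while the aryl ketone, part of the in situ deprotonated acylphloroglucinol (a vinylogous carboxylate), resists hydride, and no stereocentre is touched.

Step 11
Reactants: 17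
Product: 18 (6R)-3,5-dihydroxy-2-{(2R)-2-hydroxy-2-[(1S,2R,3R)-3-hydroxy-2-(hydroxymethyl)-3-methylcyclopentyl]propyl}-6-methyl-4-[(2S)-2-methylbutanoyl]-6-(3-methylbut-2-en-1-yl)cyclohexa-2,4-dien-1-one
Conditions: prenyl acetate (1.2 equiv), Pd2(dba)3·CHCl3 (2.5 mol %), (R,R)-N,N'-(cyclohexane-1,2-diyl)bis[2-(diphenylphosphanyl)benzamide] (7.5 mol %), Cs2CO3 (1.1 equiv), THF, 0 °C → rt
Reagents that add atoms: 3-methylbut-2-en-1-yl acetate, CC(=O)OCC=C(C)C
Why: In this Tsuji–Trost dearomative C-allylation with a zerovalent palladium catalyst the phenoxide should attack the unsubstituted terminus of the π-prenyl complex through its methyl-bearing ring carbon C3 (the other substituted ring carbon carries a neopentyl-type group), and the new quaternary centre should be set by the chiral diphosphine (catalyst control, the ligand enantiomer to be fixed by a screen).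

Step 12
Reactants: 18
Product: 20 C12,C13-bis(trimethylsilyl) ether of 18, via pentakis(trimethylsilyl) ether 19 (not isolated)
Conditions: N-(trimethylsilyl)imidazole (8 equiv), CH2Cl2, rt; then K2CO3 (0.2 equiv), MeOH, 0 °C
Reagents that add atoms: N-(trimethylsilyl)imidazole, C[Si](C)(C)n1ccnc1
Why: Exhaustive silylation followed by selective methanolysis of the labile enol and primary silyl ethers should leave only the two hindered tertiary silyl ethers, so that neither tertiary hydroxyl can close a cyclic ether onto the primary carbon once it is activated, and no stereocentre is touched.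

Step 13
Reactants: 20
Product: 23 target, via alkoxyphosphonium betaine 21 (not isolated), via bis(trimethylsilyl) spirocycle 22 (not isolated)
Conditions: PPh3 (1.5 equiv), DIAD (1.5 equiv), THF (0.01 M), 0 → 40 °C; then HF·pyridine, 0 °C
Reagents that add atoms: none
Why: In this intramolecular Mitsunobu C-alkylation the acidic trione protonates the betaine, the primary alcohol is activated as its alkoxyphosphonium and should be displaced by the enolic ring carbon C5 in a 6-(enolexo)-exo-tet closure (O-alkylation would need an eight-membered ring), the spiro centre being set by approach of C7 to the C5 face anti to the prenyl group of C3 (1,3-induction, expected to be modest), after which fluoride removes the two silyl ethers.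

**Compound list**

1 | (R)-2-methylglycidol, [(2R)-2-methyloxiran-2-yl]methanol | C[C@@]1(CO)CO1 | starting material
2 | (S)-tert-butyl[(2-methyloxiran-2-yl)methoxy]diphenylsilane | C[C@@]1(CO[Si](c2ccccc2)(c2ccccc2)C(C)(C)C)CO1 | intermediate
3 | sulfonium betaine, (2S)-1-[(tert-butyldiphenylsilyl)oxy]-4-(dimethylsulfaniumyl)-2-methylbutan-2-olate | C[S+](C)CC[C@](C)([O-])CO[Si](c1ccccc1)(c1ccccc1)C(C)(C)C | intermediate
4 | (2S)-1-[(tert-butyldiphenylsilyl)oxy]-2-methylbut-3-en-2-ol | C=C[C@@](C)(CO[Si](c1ccccc1)(c1ccccc1)C(C)(C)C)O | intermediate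
5 | (2S)-1-[(tert-butyldiphenylsilyl)oxy]-2-methylbut-3-en-2-yl prop-2-enoate | C=CC(=O)O[C@](C)(CO[Si](c1ccccc1)(c1ccccc1)C(C)(C)C)C=C | intermediate
6 | (5S)-5-{[(tert-butyldiphenylsilyl)oxy]methyl}-5-methylfuran-2(5H)-one | O=C1C=C[C@@](C)(CO[Si](c2ccccc2)(c2ccccc2)C(C)(C)C)O1 | intermediate
7 | 1-methylcyclopropan-1-ol | CC1(O)CC1 | starting material
8 | lactone enolate, caesium enolate of (4S,5S)-5-{[(tert-butyldiphenylsilyl)oxy]methyl}-5-methyl-4-(3-oxobutyl)dihydrofuran-2(3H)-one | CC(=O)CC[C@H]1C=C([O-])O[C@]1(C)CO[Si](c2ccccc2)(c2ccccc2)C(C)(C)C.[Cs+] | intermediate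
9 | (3S,3aS,6R,6aS)-3-{[(tert-butyldiphenylsilyl)oxy]methyl}-6-hydroxy-3,6-dimethylhexahydro-1H-cyclopenta[c]furan-1-one (cis-fused; hydroxyl syn to the lactone carbonyl; cyclopentane anti to CH2OSi) | O=C1O[C@](C)(CO[Si](c3ccccc3)(c3ccccc3)C(C)(C)C)[C@H]2CC[C@@](C)(O)[C@@H]12 | intermediate
10 | (3S,3aS,6R,6aS)-6-hydroxy-3-(hydroxymethyl)-3,6-dimethylhexahydro-1H-cyclopenta[c]furan-1-one | OC[C@@]1(C)OC(=O)[C@H]2[C@@H]1CC[C@@]2(C)O | intermediate
11 | (3S,3aS,6R,6aS)-6-hydroxy-3,6-dimethyl-1-oxohexahydro-1H-cyclopenta[c]furan-3-carbaldehyde | O=C[C@@]1(C)OC(=O)[C@H]2[C@@H]1CC[C@@]2(C)O | intermediate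
12 | 2-methylbenzene-1,3,5-triol (2-methylphloroglucinol) | Cc1c(O)cc(O)cc1O | starting material
13 | (2S)-2-methylbutanoyl chloride | CC[C@H](C)C(Cl)=O | starting material
14 | (2S)-2-methyl-1-(2,4,6-trihydroxy-3-methylphenyl)butan-1-one | CC[C@H](C)C(=O)c1c(O)cc(O)c(C)c1O | intermediate
15 | ortho-quinone methide from 11 and 14 (exocyclic C5=C14 alkene, geometry not defined) | CC[C@H](C)C(=O)C1=C(O)C(C)=C(O)C(=C[C@@]2(C)OC(=O)[C@H]3[C@@H]2CC[C@@]3(C)O)C1=O | intermediate
16 | (2S)-1-(2,4,6-trihydroxy-3-{[(3R,3aS,6R,6aS)-6-hydroxy-3,6-dimethyl-1-oxohexahydro-1H-cyclopenta[c]furan-3-yl]methyl}-5-methylphenyl)-2-methylbutan-1-one | CC[C@H](C)C(=O)c1c(O)c(C)c(O)c(C[C@@]2(C)OC(=O)[C@H]3[C@@H]2CC[C@@]3(C)O)c1O | intermediate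
17 | (2S)-1-(2,4,6-trihydroxy-3-{(2R)-2-hydroxy-2-[(1S,2R,3R)-3-hydroxy-2-(hydroxymethyl)-3-methylcyclopentyl]propyl}-5-methylphenyl)-2-methylbutan-1-one | CC[C@H](C)C(=O)c1c(O)c(C)c(O)c(C[C@@](C)(O)[C@H]2CC[C@@](C)(O)[C@H]2CO)c1O | intermediate
18 | (6R)-3,5-dihydroxy-2-{(2R)-2-hydroxy-2-[(1S,2R,3R)-3-hydroxy-2-(hydroxymethyl)-3-methylcyclopentyl]propyl}-6-methyl-4-[(2S)-2-methylbutanoyl]-6-(3-methylbut-2-en-1-yl)cyclohexa-2,4-dien-1-one | CC[C@H](C)C(=O)C1=C(O)[C@@](C)(CC=C(C)C)C(=O)C(C[C@@](C)(O)[C@H]2CC[C@@](C)(O)[C@H]2CO)=C1O | intermediate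
19 | pentakis(trimethylsilyl) ether of 18 (both enol oxygens, the primary and both tertiary hydroxyls silylated) | CC[C@H](C)C(=O)C1=C(O[Si](C)(C)C)[C@@](C)(CC=C(C)C)C(=O)C(C[C@@](C)(O[Si](C)(C)C)[C@H]2CC[C@@](C)(O[Si](C)(C)C)[C@H]2CO[Si](C)(C)C)=C1O[Si](C)(C)C | intermediate
20 | C12,C13-bis(trimethylsilyl) ether of 18 (only the two tertiary hydroxyls silylated) | CC[C@H](C)C(=O)C1=C(O)[C@@](C)(CC=C(C)C)C(=O)C(C[C@@](C)(O[Si](C)(C)C)[C@H]2CC[C@@](C)(O[Si](C)(C)C)[C@H]2CO)=C1O | intermediate
21 | alkoxyphosphonium betaine of 20 (primary oxygen bound to triphenylphosphonium, trione as enolate) | CC[C@H](C)C(=O)C1=C([O-])[C@@](C)(CC=C(C)C)C(=O)C(C[C@@](C)(O[Si](C)(C)C)[C@H]2CC[C@@](C)(O[Si](C)(C)C)[C@H]2CO[P+](c3ccccc3)(c3ccccc3)c3ccccc3)=C1O | intermediate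
22 | C12,C13-bis(trimethylsilyl) ether of the target | CC[C@H](C)C(=O)C1=C(O)[C@@](C)(CC=C(C)C)C(=O)[C@]2(C[C@H]3[C@H](CC[C@@]3(C)O[Si](C)(C)C)[C@](C)(O[Si](C)(C)C)C2)C1=O | intermediate
23 | target (3R, 5R spiro, 8S, 9S, 12R, 13R, acyl side chain 2S; cis ring fusion, both tertiary hydroxyls anti to the ring-fusion hydrogens) | CC[C@H](C)C(=O)C1=C(O)[C@@](C)(CC=C(C)C)C(=O)[C@]2(C[C@H]3[C@H](CC[C@@]3(C)O)[C@](C)(O)C2)C1=O | target

**Step count**

Total steps: 13. Longest linear sequence: 12 steps (steps 1–7 and 9–13, from 1); step 8 is a one-step branch.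

**Steps most likely to fail**

Step 5 (Proposed new method). What may go wrong:
- protonation of the lactone enolate before the aldol closure, so that the cascade stops after the radical addition;
- base-mediated scrambling through ketone enolates;
- inefficient oxidation of the aliphatic cyclopropanol;
- insufficient facial discrimination between methyl and silyloxymethyl in the radical addition.

Fallback with known chemistry, setting out from 6 and returning at 9: copper-catalysed conjugate addition of [2-(2-methyl-1,3-dioxolan-2-yl)ethyl]magnesium bromide (CuBr·SMe2, Me3SiCl, THF, −78 °C), again anti to the silyloxymethyl group, with bromination of the resulting silyl ketene acetal by N-bromosuccinimide in the same flask, should give the trans α-bromo lactone ketal F1. Pyridinium p-toluenesulfonate in acetone/water should unmask the ketone to give the α-bromo keto lactone F2. SmI2 (THF, −78 °C) should then generate the enolate regiospecifically at C8 and close the cyclopentanol by a chelated intramolecular Reformatsky reaction, giving 9.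

Step 13. What may go wrong:
- O-alkylation or decomposition of the alkoxyphosphonium outcompeting C-alkylation, because C5 reacts through a minor tautomer of the trione anion;
- poor facial selectivity at the planar C5, since the 1,3-induction from C3 (methyl against prenyl) is weak;
- premature loss of a tertiary silyl ether followed by cyclic ether formation.

Fallback, setting out from 10 and returning at 23. It reverses the order of the two bonds to C5 and generates the C13 hydroxyl in the ring closure itself.
- Tosylation of the primary alcohol (TsCl, pyridine) should give the tosylate F3.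
- i-Bu2AlH (CH2Cl2, −78 °C) should give the lactol F4.
- Reductive alkylation of 14 with F4 under the conditions of step 9 should form the C5–C7 bond and free the C13 hydroxyl, giving the hydroxy tosylate F5.
- K2CO3 in MeOH should close the epoxide F6.
- Cs2CO3 in DMF should then let ring carbon C5 open the epoxide at C14 (6-exo-tet dearomative alkylation), giving the spiro-dienone F7; its C5 epimers would be separated.
- The ligand-controlled prenylation of step 11, now at the only remaining nucleophilic ring carbon and with whichever ligand enantiomer is found to set 3R in a screen on F7, should give 23.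

Step 11. What may go wrong:
- alkylation at the other substituted ring carbon or at oxygen;
- attack at the tertiary terminus of the π-prenyl unit;
- insufficient ligand control in the presence of the remote stereocentres.

Fallback, setting out from 17 and returning at 18: the same zerovalent palladium/diphosphine system with allyl acetate, for which asymmetric allylic dearomatisation is best precedented, should give the C3-allyl compound F8. Cross-metathesis with 2-methylbut-2-ene (second-generation Grubbs catalyst, CH2Cl2, 40 °C) should then build the prenyl group and give 18.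

Further compounds
F1 | step 5 | (4R,5S)-3-bromo-5-{[(tert-butyldiphenylsilyl)oxy]methyl}-5-methyl-4-[2-(2-methyl-1,3-dioxolan-2-yl)ethyl]dihydrofuran-2(3H)-one, bromine trans to the C4 side chain | O=C1O[C@](C)(CO[Si](c2ccccc2)(c2ccccc2)C(C)(C)C)[C@@H](CCC2(C)OCCO2)[C@@H]1Br
F2 | step 5 | (4R,5S)-3-bromo-5-{[(tert-butyldiphenylsilyl)oxy]methyl}-5-methyl-4-(3-oxobutyl)dihydrofuran-2(3H)-one, bromine trans to the C4 side chain | O=C1O[C@](C)(CO[Si](c2ccccc2)(c2ccccc2)C(C)(C)C)[C@@H](CCC(C)=O)[C@@H]1Br
F3 | step 13 | [(3S,3aS,6R,6aS)-6-hydroxy-3,6-dimethyl-1-oxohexahydro-1H-cyclopenta[c]furan-3-yl]methyl 4-methylbenzenesulfonate | Cc1ccc(cc1)S(=O)(=O)OC[C@@]1(C)OC(=O)[C@H]2[C@@H]1CC[C@@]2(C)O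
F4 | step 13 | lactol of F3 (lactone carbonyl reduced to the hemiacetal, anomeric mixture) | Cc1ccc(cc1)S(=O)(=O)OC[C@@]1(C)OC(O)[C@H]2[C@@H]1CC[C@@]2(C)O
F5 | step 13 | 14 alkylated at its free ring carbon with the C7 methylene, carrying the free C13 hydroxyl and the C14 tosylate | CC[C@H](C)C(=O)c1c(O)c(C)c(O)c(C[C@H]2[C@H](CC[C@@]2(C)O)[C@](C)(O)COS(=O)(=O)c2ccc(C)cc2)c1O
F6 | step 13 | 2-methyloxirane formed from F5 (C13–O–C14 epoxide) | CC[C@H](C)C(=O)c1c(O)c(C)c(O)c(C[C@H]2[C@H](CC[C@@]2(C)O)[C@@]2(C)CO2)c1O
F7 | step 13 | spiro-dienone, the target lacking the prenyl group (C3 methyl-bearing enol carbon) | CC[C@H](C)C(=O)C1=C(O)C(C)=C(O)[C@]2(C[C@H]3[C@H](CC[C@@]3(C)O)[C@](C)(O)C2)C1=O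
F8 | step 11 | C3-allyl analogue of 18 (prop-2-en-1-yl in place of 3-methylbut-2-en-1-yl) | CC[C@H](C)C(=O)C1=C(O)[C@@](C)(CC=C)C(=O)C(C[C@@](C)(O)[C@H]2CC[C@@](C)(O)[C@H]2CO)=C1O
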